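**Retrosynthetic overview**

- The strategy rests on C6 of ring B (C5–C10, drimane numbering): it is an allylic carbinol bonded to C7 of the C7=C8 alkene. The C6–C7 bond is therefore cut last, back to a C7 (Z)-alkenyl iodide and a C6 aldehyde held cis on ring A (chromium/nickel alkenyl–aldehyde closure).
- After the closure: acylation of O6 with the trienoic acid, desilylation, oxidation of C12 to the aldehyde, cleavage of the C11 ester.
- C9 is cut at C8–C9: a stereodefined β-silyl alkenylmetal adds to the convex face of a cis-fused α-keto δ-lactone (C11 tied to O6). The lactone is then opened to the C11 ester and the C6 aldehyde.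
- The keto lactone comes from a cis-fused γ-lactone (C9 carbonyl) and a one-carbon acyl-anion equivalent. Ring A gets C5 and C10 by asymmetric conjugate vinylation and trans methylation of an enone ester made from 4,4-dimethylcyclohexanone; the C1 ketone is removed reductively.
- Ring order: ring A is bought, two temporary lactone rings serve as templates, ring B is formed last.

Key step: step 16

Remark 1: drimane numbering is used for every intermediate; β is the face of the C10 methyl group, so the target is 5β-H, 6β-O-acyl, 9β-OH, 9α-CO2H, 10β-CH3 (cis-fused).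
Remark 2: a free 9-hydroxyl is γ to the C6 aldehyde and would close to a five-membered lactol, so O9 is carried through the ring closure as a triethylsilyl ether; the C11 acid is carried as its 4-methoxybenzyl ester because it is made by carboxylate alkylation.

**Route**

Step 1
Reactants: 1 4,4-dimethylcyclohexan-1-one; 2 dimethyl carbonate
Product: 3 methyl 5,5-dimethyl-2-oxocyclohexane-1-carboxylate
Conditions: NaH (2.2 equiv), THF, reflux; AcOH quench
Reagents that add atoms: none
Why: Claisen-type C-acylation of the ketone enolate by dimethyl carbonate is driven by deprotonation of the β-keto ester, and the symmetric ketone can give only one regioisomer.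

Step 2
Reactants: 3 methyl 5,5-dimethyl-2-oxocyclohexane-1-carboxylate
Product: 6 methyl 3,3-dimethyl-6-oxocyclohex-1-ene-1-carboxylate, via selenide 4 (not isolated), via selenoxide 5 (not isolated)
Conditions: PhSeCl, pyridine, CH2Cl2, 0 °C; then 30% H2O2, 0 °C → rt
Reagents that add atoms: none
Why: α-Selenenylation of the β-keto ester and syn-elimination of the selenoxide toward its only β-hydrogens give the doubly activated enone, which the gem-dimethyl group keeps from tautomerising further.

Step 3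
Reactants: 6 methyl 3,3-dimethyl-6-oxocyclohex-1-ene-1-carboxylate; 7 potassium vinyltrifluoroborate
Product: 8 methyl (6S)-6-ethenyl-5,5-dimethyl-2-oxocyclohexane-1-carboxylate
Conditions: [Rh(cod)2]BF4 (3 mol %), (R)-BINAP (3.3 mol %), toluene/H2O 20:1, 100 °C
Reagents that add atoms: none
Why: Hayashi–Miyaura rhodium-catalysed asymmetric 1,4-addition sets C5, the vinylrhodium–BINAP species inserting the enone and water protonating the oxa-π-allyl; by analogy with the known sense of (S)-BINAP on cyclohex-2-enone the (R)-ligand should deliver vinyl to the required face, and the ligand antipode is used if the sense is reversed on this substrate.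

Step 4
Reactants: 8 methyl (6S)-6-ethenyl-5,5-dimethyl-2-oxocyclohexane-1-carboxylate
Product: 9 methyl (1R,6R)-6-ethenyl-1,5,5-trimethyl-2-oxocyclohexane-1-carboxylate
Conditions: K2CO3, MeI, acetone, 40 °C
Reagents that add atoms: iodomethane, CI
Why: C-Alkylation of the β-keto ester enolate takes place anti to the neighbouring pseudo-axial vinyl group, so the new C10 methyl is trans to vinyl and the ester and vinyl arms are cis.

Step 5
Reactants: 9 methyl (1R,6R)-6-ethenyl-1,5,5-trimethyl-2-oxocyclohexane-1-carboxylate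
Product: 11 cis-fused 7-hydroxy-4,4,7a-trimethylhexahydro-2-benzofuran-1(3H)-one (C7 epimers), via diol ester 10 (not isolated)
Conditions: O3, CH2Cl2/MeOH 4:1, −78 °C; NaBH4, −78 → 0 °C; then TsOH·H2O (cat.), CH2Cl2, rt
Reagents that add atoms: ozone, [O-][O+]=O
Why: Ozonolysis of the only alkene with borohydride work-up gives the C6 alcohol and reduces the C1 ketone, and the cis hydroxymethyl group then lactonises onto the neighbouring ester (five-membered ring), the C1 carbinol of either configuration being only a handle for deoxygenation.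

Step 6
Reactants: 11 cis-fused 7-hydroxy-4,4,7a-trimethylhexahydro-2-benzofuran-1(3H)-one
Product: 12 O-phenyl thionocarbonate of 11
Conditions: PhOC(S)Cl, pyridine, DMAP (cat.), CH2Cl2, rt
Reagents that add atoms: O-phenyl chlorothionoformate, S=C(Cl)Oc1ccccc1
Why: Thioacylation of the hindered secondary alcohol under non-basic conditions, which avoid retro-aldol opening of the β-hydroxy lactone, prepares the Barton–McCombie deoxygenation.

Step 7
Reactants: 12 O-phenyl thionocarbonate of 11
Product: 13 (3aR,7aS)-4,4,7a-trimethylhexahydro-2-benzofuran-1(3H)-one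
Conditions: Bu3SnH, AIBN (cat.), toluene, 100 °C
Reagents that add atoms: none
Why: Barton–McCombie radical deoxygenation, in which the stannyl radical adds to C=S, β-scission gives the C1 radical and hydrogen transfer from Bu3SnH outruns any 1,2-acyl shift.

Step 8
Reactants: 13 (3aR,7aS)-4,4,7a-trimethylhexahydro-2-benzofuran-1(3H)-one; 14 ethyl vinyl ether
Product: 16 2-ethoxy-1-[cis-2-(hydroxymethyl)-1,3,3-trimethylcyclohexyl]prop-2-en-1-one, via 1-ethoxyvinyllithium 15 (not isolated)
Conditions: 14, tBuLi, THF, −78 → 0 °C; then 13, THF, −78 °C; aq NH4Cl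
Reagents that add atoms: none
Why: Acyl substitution at the lactone carbonyl stops at the ketone stage because the lithium lactolate survives until the quench, 1-ethoxyvinyllithium acting as a masked alkoxycarbonyl anion that brings in C11 (the product may sit partly as its five-membered hemiketal, which reacts the same way in step 9).

Step 9
Reactants: 16 2-ethoxy-1-[cis-2-(hydroxymethyl)-1,3,3-trimethylcyclohexyl]prop-2-en-1-one
Product: 18 cis-fused 4a,8,8-trimethyl-4a,5,6,7,8,8a-hexahydro-1H-isochromene-3,4-dione, via ethyl keto ester 17 (not isolated)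
Conditions: O3, CH2Cl2, −78 °C; Me2S, −78 °C → rt; then TsOH·H2O (cat.), toluene, 4 Å MS, 80 °C
Reagents that add atoms: ozone, [O-][O+]=O
Why: Ozonolysis of the electron-rich enol ether turns C(OEt)=CH2 into the ethyl ester of an α-keto acid, and acid-catalysed transesterification by the cis 6-hydroxyl with removal of ethanol closes the six-membered α-keto lactone that serves as the template for C9.

Step 10
Reactants: 19 tert-butyldimethyl(prop-2-yn-1-yloxy)silane; 20 trimethyl(tributylstannyl)silane
Product: 21 (Z)-tert-butyldimethyl{[2-(tributylstannyl)-3-(trimethylsilyl)prop-2-en-1-yl]oxy}silane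
Conditions: Pd(PPh3)4 (2 mol %), THF, 65 °C
Reagents that add atoms: none
Why: Palladium-catalysed syn silylstannation of a terminal alkyne places tin on the internal and silicon on the terminal carbon on the same side, which fixes silicon cis to the carbon that will bond to C9.

Step 11
Reactants: 18 cis-fused 4a,8,8-trimethyl-4a,5,6,7,8,8a-hexahydro-1H-isochromene-3,4-dione; 21 (Z)-tert-butyldimethyl{[2-(tributylstannyl)-3-(trimethylsilyl)prop-2-en-1-yl]oxy}silane
Product: 24 12-[(tert-butyldimethylsilyl)oxy]-9β-hydroxy-7-(trimethylsilyl)-6,7-seco-5β-drim-7(Z)-en-11,6-olide, via alkenyllithium 22 (not isolated), via alkenylcerium dichloride 23 (not isolated)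
Conditions: 21, nBuLi, THF, −78 °C; CeCl3 (anhydrous), THF, −78 °C; then 18, −78 °C; aq NH4Cl
Reagents that add atoms: none
Why: Tin–lithium exchange with retention, transmetalation to cerium and 1,2-addition to the activated, non-enolisable ketone (the organocerium spares the lactone) should occur on the convex face of the cis-fused bicycle, the face of the C10 methyl and H5 away from ring A and its C4 carbon, which puts C8 cis to the C10 methyl on the lactone ring and the hydroxyl toward ring A, the C9 configuration of the target.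

Step 12
Reactants: 24 12-[(tert-butyldimethylsilyl)oxy]-9β-hydroxy-7-(trimethylsilyl)-6,7-seco-5β-drim-7(Z)-en-11,6-olide
Product: 25 12-[(tert-butyldimethylsilyl)oxy]-9β-hydroxy-7-iodo-6,7-seco-5β-drim-7(Z)-en-11,6-olide
Conditions: N-iodosuccinimide, (CF3)2CHOH, 0 °C
Reagents that add atoms: N-iodosuccinimide, O=C1CCC(=O)N1I
Why: Electrophilic ipso-iododesilylation through the β-silyl cation proceeds with retention of alkene geometry, so iodine stays cis to C9.

Step 13
Reactants: 25 12-[(tert-butyldimethylsilyl)oxy]-9β-hydroxy-7-iodo-6,7-seco-5β-drim-7(Z)-en-11,6-olide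
Product: 27 4-methoxybenzyl 12-[(tert-butyldimethylsilyl)oxy]-6,9β-dihydroxy-7-iodo-6,7-seco-5β-drim-7(Z)-en-11-oate, via lithium carboxylate 26 (not isolated)
Conditions: LiOH·H2O (1.1 equiv), THF/H2O 3:1, rt; evaporate; 4-methoxybenzyl chloride, Bu4NI (cat.), DMF, rt
Reagents that add atoms: lithium hydroxide, [Li+].[OH-]; 4-methoxybenzyl chloride, COc1ccc(CCl)cc1
Why: Saponification of the δ-lactone and SN2 alkylation of the carboxylate, the only good nucleophile under these neutral conditions, give the ring-opened ester with the primary and tertiary hydroxyls free.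

Step 14
Reactants: 27 4-methoxybenzyl 12-[(tert-butyldimethylsilyl)oxy]-6,9β-dihydroxy-7-iodo-6,7-seco-5β-drim-7(Z)-en-11-oate
Product: 28 4-methoxybenzyl 12-[(tert-butyldimethylsilyl)oxy]-7-iodo-6,9β-bis[(triethylsilyl)oxy]-6,7-seco-5β-drim-7(Z)-en-11-oate
Conditions: Et3SiOTf (3 equiv), 2,6-lutidine, CH2Cl2, −78 → 0 °C
Reagents that add atoms: triethylsilyl trifluoromethanesulfonate, CC[Si](CC)(CC)OS(=O)(=O)C(F)(F)F
Why: The silyl triflate silylates both hydroxyls, and capping O9 keeps the later C6 aldehyde from closing to a five-membered lactol.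

Step 15
Reactants: 28 4-methoxybenzyl 12-[(tert-butyldimethylsilyl)oxy]-7-iodo-6,9β-bis[(triethylsilyl)oxy]-6,7-seco-5β-drim-7(Z)-en-11-oate
Product: 29 4-methoxybenzyl 12-[(tert-butyldimethylsilyl)oxy]-7-iodo-6-oxo-9β-[(triethylsilyl)oxy]-6,7-seco-5β-drim-7(Z)-en-11-oate
Conditions: (COCl)2, DMSO, CH2Cl2, −78 → −30 °C; iPr2NEt, −78 → 0 °C
Reagents that add atoms: none
Why: Swern conditions cleave and oxidise a primary triethylsilyl ether directly to the aldehyde while the tertiary triethylsilyl and primary tert-butyldimethylsilyl ethers stay, and the hindered base at low temperature protects the C5 stereocentre α to the new aldehyde.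

Step 16
Reactants: 29 4-methoxybenzyl 12-[(tert-butyldimethylsilyl)oxy]-7-iodo-6-oxo-9β-[(triethylsilyl)oxy]-6,7-seco-5β-drim-7(Z)-en-11-oate
Product: 31 4-methoxybenzyl 12-[(tert-butyldimethylsilyl)oxy]-6β-hydroxy-9β-[(triethylsilyl)oxy]-5β-drim-7-en-11-oate, via 6-O-trimethylsilyl ether 30 (not isolated)
Conditions: CrCl2 (15 mol %), NiCl2(dme) (3 mol %), Me3SiCl (2 equiv), Et4NBF4 (0.1 M), DMF, 5 mM in 29, undivided cell, aluminium anode, nickel-foam cathode, constant current, rt; then aq citric acid, THF, 0 °C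
Reagents that add atoms: none
Why: Zerovalent nickel made at the cathode inserts into the C7–I bond and passes the alkenyl group to trivalent chromium; the alkenylchromium adds to the C6 aldehyde, Me3SiCl silylates the chromium alkoxide and the cathode returns trivalent to divalent chromium, so CrCl2 turns over. The closest known reaction is the intramolecular Nozaki–Hiyama–Kishi alkenyl iodide–aldehyde cyclisation in its electrochemically driven, chromium-catalytic form. Ring B closes in a 6-exo-trig mode by forming C6–C7, and because iodine is cis to C9 the (Z)-alkene becomes the endocyclic C7=C8 bond unchanged. The new C6 stereocentre is controlled by the chair-like transition state of the ring-A conformer that keeps the bulky C9 equatorial, with C1 axial on the forming ring B: the chromium-bound carbonyl oxygen takes the pseudo-equatorial site away from C1, which is the β face, cis to H5. The step needs this facial selectivity and chemoselectivity for the aldehyde over the ester and silyl ethers; the cis ring-A arms and the O9 silyl ether (which also keeps the aldehyde open) secure the first, and the mild non-basic organochromium reagent secures the second and leaves the C5 stereocentre untouched.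

Step 17
Reactants: 31 4-methoxybenzyl 12-[(tert-butyldimethylsilyl)oxy]-6β-hydroxy-9β-[(triethylsilyl)oxy]-5β-drim-7-en-11-oate; 32 (2E,4E,6E)-octa-2,4,6-trienoic acid
Product: 33 4-methoxybenzyl 12-[(tert-butyldimethylsilyl)oxy]-6β-[(2E,4E,6E)-octa-2,4,6-trienoyloxy]-9β-[(triethylsilyl)oxy]-5β-drim-7-en-11-oate
Conditions: EDC·HCl, DMAP, CH2Cl2, 0 °C → rt
Reagents that add atoms: none
Why: Steglich esterification acylates the only free hydroxyl, the secondary allylic O6, with retention at C6.

Step 18
Reactants: 33 4-methoxybenzyl 12-[(tert-butyldimethylsilyl)oxy]-6β-[(2E,4E,6E)-octa-2,4,6-trienoyloxy]-9β-[(triethylsilyl)oxy]-5β-drim-7-en-11-oate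
Product: 34 4-methoxybenzyl 9β,12-dihydroxy-6β-[(2E,4E,6E)-octa-2,4,6-trienoyloxy]-5β-drim-7-en-11-oate
Conditions: HF·pyridine (excess), pyridine, THF, 0 °C → rt
Reagents that add atoms: none
Why: Buffered fluoride cleaves both silyl ethers without touching the esters, and any tertiary silyl ether that resisted would still be removed by the acid of step 20.

Step 19
Reactants: 34 4-methoxybenzyl 9β,12-dihydroxy-6β-[(2E,4E,6E)-octa-2,4,6-trienoyloxy]-5β-drim-7-en-11-oate
Product: 35 4-methoxybenzyl 9β-hydroxy-6β-[(2E,4E,6E)-octa-2,4,6-trienoyloxy]-12-oxo-5β-drim-7-en-11-oate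
Conditions: MnO2, CH2Cl2, rt
Reagents that add atoms: none
Why: MnO2 oxidises only the primary allylic alcohol to the enal under neutral conditions, which also limits lactonisation of the hydroxy ester.

Step 20
Reactants: 35 4-methoxybenzyl 9β-hydroxy-6β-[(2E,4E,6E)-octa-2,4,6-trienoyloxy]-12-oxo-5β-drim-7-en-11-oate
Product: 36 9β-hydroxy-6β-[(2E,4E,6E)-octa-2,4,6-trienoyloxy]-12-oxo-5β-drim-7-en-11-oic acid (CNP0234478.8)
Conditions: TFA, anisole, CH2Cl2, 0 °C
Reagents that add atoms: none
Why: Acidolysis of the 4-methoxybenzyl ester by alkyl–oxygen cleavage, with the benzylic cation trapped by anisole, frees the C11 acid without touching the trienoate, the enal or the tertiary alcohol.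

**Compound list**

1 | 4,4-dimethylcyclohexan-1-one | CC1(C)CCC(=O)CC1 | starting material
2 | dimethyl carbonate | COC(=O)OC | starting material
3 | methyl 5,5-dimethyl-2-oxocyclohexane-1-carboxylate (racemic, keto/enol) | COC(=O)C1CC(C)(C)CCC1=O | intermediate
4 | methyl 5,5-dimethyl-2-oxo-1-(phenylselanyl)cyclohexane-1-carboxylate | COC(=O)C1([Se]c2ccccc2)CC(C)(C)CCC1=O | intermediate (not isolated)
5 | methyl 5,5-dimethyl-2-oxo-1-(phenylseleninyl)cyclohexane-1-carboxylate | COC(=O)C1([Se](=O)c2ccccc2)CC(C)(C)CCC1=O | intermediate (not isolated)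
6 | methyl 3,3-dimethyl-6-oxocyclohex-1-ene-1-carboxylate | COC(=O)C1=CC(C)(C)CCC1=O | intermediate
7 | potassium vinyltrifluoroborate | C=C[B-](F)(F)F.[K+] | starting material
8 | methyl (6S)-6-ethenyl-5,5-dimethyl-2-oxocyclohexane-1-carboxylate (C1 epimers and enol) | COC(=O)C1C(=O)CCC(C)(C)[C@H]1C=C | intermediate
9 | methyl (1R,6R)-6-ethenyl-1,5,5-trimethyl-2-oxocyclohexane-1-carboxylate | COC(=O)[C@@]1(C)C(=O)CCC(C)(C)[C@H]1C=C | intermediate
10 | methyl 2-hydroxy-6-(hydroxymethyl)-1,5,5-trimethylcyclohexane-1-carboxylate (ester and hydroxymethyl cis; C2 epimers) | COC(=O)[C@@]1(C)C(O)CCC(C)(C)[C@H]1CO | intermediate (not isolated)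
11 | 7-hydroxy-4,4,7a-trimethylhexahydro-2-benzofuran-1(3H)-one (cis-fused, 3a-H and 7a-CH3 cis; C7 epimers) | O=C2[C@@]1(C)C(O)CCC(C)(C)[C@H]1CO2 | intermediate
12 | O-phenyl O-(4,4,7a-trimethyl-1-oxo-octahydro-2-benzofuran-7-yl) thionocarbonate (cis-fused; C7 epimers) | O=C2[C@@]1(C)C(OC(=S)Oc3ccccc3)CCC(C)(C)[C@H]1CO2 | intermediate
13 | (3aR,7aS)-4,4,7a-trimethylhexahydro-2-benzofuran-1(3H)-one | O=C2[C@@]1(C)CCCC(C)(C)[C@H]1CO2 | intermediate
14 | ethyl vinyl ether | C=COCC | starting material
15 | 1-ethoxyvinyllithium | [Li]C(=C)OCC | intermediate (not isolated)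
16 | 2-ethoxy-1-[2-(hydroxymethyl)-1,3,3-trimethylcyclohexyl]prop-2-en-1-one (acyl and hydroxymethyl cis; may sit as its hemiketal) | CCOC(=C)C(=O)[C@@]1(C)CCCC(C)(C)[C@H]1CO | intermediate
17 | ethyl 2-[2-(hydroxymethyl)-1,3,3-trimethylcyclohexyl]-2-oxoacetate (acyl and hydroxymethyl cis) | CCOC(=O)C(=O)[C@@]1(C)CCCC(C)(C)[C@H]1CO | intermediate (not isolated)
18 | 4a,8,8-trimethyl-4a,5,6,7,8,8a-hexahydro-1H-isochromene-3,4-dione (cis-fused, 4a-CH3 and 8a-H cis) | O=C2C(=O)[C@@]1(C)CCCC(C)(C)[C@H]1CO2 | intermediate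
19 | tert-butyldimethyl(prop-2-yn-1-yloxy)silane | C#CCO[Si](C)(C)C(C)(C)C | starting material
20 | trimethyl(tributylstannyl)silane | C[Si](C)(C)[Sn](CCCC)(CCCC)CCCC | starting material
21 | (Z)-tert-butyldimethyl{[2-(tributylstannyl)-3-(trimethylsilyl)prop-2-en-1-yl]oxy}silane (Si cis to Sn) | C[Si](C)(C)/C=C(/CO[Si](C)(C)C(C)(C)C)[Sn](CCCC)(CCCC)CCCC | intermediate
22 | {3-[(tert-butyldimethylsilyl)oxy]-1-(trimethylsilyl)prop-1-en-2-yl}lithium (Si cis to Li) | C[Si](C)(C)/C=C(/CO[Si](C)(C)C(C)(C)C)[Li] | intermediate (not isolated)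
23 | {3-[(tert-butyldimethylsilyl)oxy]-1-(trimethylsilyl)prop-1-en-2-yl}cerium dichloride (Si cis to Ce) | C[Si](C)(C)/C=C(/CO[Si](C)(C)C(C)(C)C)[Ce](Cl)Cl | intermediate (not isolated)
24 | 12-[(tert-butyldimethylsilyl)oxy]-9β-hydroxy-7-(trimethylsilyl)-6,7-seco-5β-drim-7(Z)-en-11,6-olide (δ-lactone; C9 as in 31) | C[Si](C)(C)/C=C(/CO[Si](C)(C)C(C)(C)C)[C@@](O)(C(=O)O2)[C@@]1(C)CCCC(C)(C)[C@H]1C2 | intermediate
25 | 12-[(tert-butyldimethylsilyl)oxy]-9β-hydroxy-7-iodo-6,7-seco-5β-drim-7(Z)-en-11,6-olide | I/C=C(/CO[Si](C)(C)C(C)(C)C)[C@@](O)(C(=O)O2)[C@@]1(C)CCCC(C)(C)[C@H]1C2 | intermediate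
26 | lithium 12-[(tert-butyldimethylsilyl)oxy]-6,9β-dihydroxy-7-iodo-6,7-seco-5β-drim-7(Z)-en-11-oate | I/C=C(/CO[Si](C)(C)C(C)(C)C)[C@@](O)(C(=O)[O-])[C@@]1(C)CCCC(C)(C)[C@H]1CO.[Li+] | intermediate (not isolated)
27 | 4-methoxybenzyl 12-[(tert-butyldimethylsilyl)oxy]-6,9β-dihydroxy-7-iodo-6,7-seco-5β-drim-7(Z)-en-11-oate | I/C=C(/CO[Si](C)(C)C(C)(C)C)[C@@](O)(C(=O)OCc1ccc(OC)cc1)[C@@]2(C)CCCC(C)(C)[C@H]2CO | intermediate
28 | 4-methoxybenzyl 12-[(tert-butyldimethylsilyl)oxy]-7-iodo-6,9β-bis[(triethylsilyl)oxy]-6,7-seco-5β-drim-7(Z)-en-11-oate | I/C=C(/CO[Si](C)(C)C(C)(C)C)[C@@](O[Si](CC)(CC)CC)(C(=O)OCc1ccc(OC)cc1)[C@@]2(C)CCCC(C)(C)[C@H]2CO[Si](CC)(CC)CC | intermediate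
29 | 4-methoxybenzyl 12-[(tert-butyldimethylsilyl)oxy]-7-iodo-6-oxo-9β-[(triethylsilyl)oxy]-6,7-seco-5β-drim-7(Z)-en-11-oate (key-step precursor; iodine cis to C9, ring-A arms cis) | I/C=C(/CO[Si](C)(C)C(C)(C)C)[C@@](O[Si](CC)(CC)CC)(C(=O)OCc1ccc(OC)cc1)[C@@]2(C)CCCC(C)(C)[C@H]2C=O | intermediate
30 | 4-methoxybenzyl 12-[(tert-butyldimethylsilyl)oxy]-9β-[(triethylsilyl)oxy]-6β-[(trimethylsilyl)oxy]-5β-drim-7-en-11-oate | C[Si](C)(C)O[C@@H]1C=C(CO[Si](C)(C)C(C)(C)C)[C@@](O[Si](CC)(CC)CC)(C(=O)OCc3ccc(OC)cc3)[C@@]2(C)CCCC(C)(C)[C@@H]12 | intermediate (not isolated)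
31 | 4-methoxybenzyl 12-[(tert-butyldimethylsilyl)oxy]-6β-hydroxy-9β-[(triethylsilyl)oxy]-5β-drim-7-en-11-oate (key-step product) | O[C@@H]1C=C(CO[Si](C)(C)C(C)(C)C)[C@@](O[Si](CC)(CC)CC)(C(=O)OCc3ccc(OC)cc3)[C@@]2(C)CCCC(C)(C)[C@@H]12 | intermediate
32 | (2E,4E,6E)-octa-2,4,6-trienoic acid | C/C=C/C=C/C=C/C(=O)O | starting material
33 | 4-methoxybenzyl 12-[(tert-butyldimethylsilyl)oxy]-6β-[(2E,4E,6E)-octa-2,4,6-trienoyloxy]-9β-[(triethylsilyl)oxy]-5β-drim-7-en-11-oate | C/C=C/C=C/C=C/C(=O)O[C@@H]1C=C(CO[Si](C)(C)C(C)(C)C)[C@@](O[Si](CC)(CC)CC)(C(=O)OCc3ccc(OC)cc3)[C@@]2(C)CCCC(C)(C)[C@@H]12 | intermediate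
34 | 4-methoxybenzyl 9β,12-dihydroxy-6β-[(2E,4E,6E)-octa-2,4,6-trienoyloxy]-5β-drim-7-en-11-oate | C/C=C/C=C/C=C/C(=O)O[C@@H]1C=C(CO)[C@@](O)(C(=O)OCc3ccc(OC)cc3)[C@@]2(C)CCCC(C)(C)[C@@H]12 | intermediate
35 | 4-methoxybenzyl 9β-hydroxy-6β-[(2E,4E,6E)-octa-2,4,6-trienoyloxy]-12-oxo-5β-drim-7-en-11-oate | C/C=C/C=C/C=C/C(=O)O[C@@H]1C=C(C=O)[C@@](O)(C(=O)OCc3ccc(OC)cc3)[C@@]2(C)CCCC(C)(C)[C@@H]12 | intermediate
36 | 9β-hydroxy-6β-[(2E,4E,6E)-octa-2,4,6-trienoyloxy]-12-oxo-5β-drim-7-en-11-oic acid (CNP0234478.8) | C/C=C/C=C/C=C/C(=O)O[C@@H]1C=C(C=O)[C@@](O)(C(=O)O)[C@@]2(C)CCCC(C)(C)[C@@H]12 | target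

**Step count and risks**

Total step count: 20 (19 in the main line plus step 10 for alkenylstannane 21). Longest linear sequence: 19 steps from 1 to 36 (steps 1–9 and 11–20).

The three steps most likely to fail:

Step 16 (ring closure). The closure may run through the other ring-A chair (C9 axial), which places the carbinol oxygen trans to H5; a slow closure also leaves time for protodemetalation of the alkenylchromium. The fallback keeps the ring closure but sets C6 by invertive esterification instead of by the closure. It sets out from 29, which under the step-16 conditions would then give 4-methoxybenzyl 12-[(tert-butyldimethylsilyl)oxy]-6α-hydroxy-9β-[(triethylsilyl)oxy]-5β-drim-7-en-11-oate F1. Treating F1 with acid 32, PPh3 and diisopropyl azodicarboxylate (toluene, 0 °C → rt, Mitsunobu reaction) should displace the activated 6α-oxygen with inversion and give ester 33 directly, where the route is rejoined before step 18.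

Step 3 (asymmetric vinylation). Insertion at a β-carbon next to the quaternary C4 may be sluggish, and the facial selectivity of the catalyst may erode on an enone that carries an α-ester. The fallback replaces catalyst control by a covalently bound auxiliary whose diastereomers can be separated. It sets out from keto ester 3: transesterification with (1R,2S,5R)-8-phenylmenthol (DMAP, toluene, reflux, methanol distilled off) gives the 8-phenylmenthyl keto ester F2. Dehydrogenation with DDQ (1,4-dioxane, reflux) gives the 8-phenylmenthyl enone ester F3. Copper-mediated conjugate addition of vinylmagnesium bromide (CuBr·SMe2, THF, −78 °C) with trapping of the enolate by MeI/DMPU gives the 8-phenylmenthyl vinyl methyl keto ester F4, the aryl group shielding one face of the enoate; the wanted diastereomer is purified by chromatography. Ozonolysis with NaBH4 work-up as in step 5 gives the 8-phenylmenthyl diol ester F5, and acid-catalysed lactonisation expels the auxiliary and returns the route to hydroxy lactone 11.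

Step 13 (lactone opening). The freed 6-hydroxyl may close back onto the C11 carbonyl with loss of 4-methoxybenzyl alcohol during or after the carboxylate alkylation. The fallback protects O6 before the ester is made. It sets out from 25: saponification as before gives lithium carboxylate 26, which is treated in the same flask with Et3SiCl and imidazole (DMF) to give the triethylsilyl ester 6-O-triethylsilyl ether F6. Aqueous NaHCO3 work-up hydrolyses the silyl ester to the 6-O-triethylsilyl hydroxy acid F7. Alkylation of its carboxylate (4-methoxybenzyl chloride, KHCO3, DMF) gives the 6-O-triethylsilyl 4-methoxybenzyl ester F8, and Et3SiOTf/2,6-lutidine at O9 returns the route to bis-silyl ether 28.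

**Further compounds**

F1 | step 16 | 4-methoxybenzyl 12-[(tert-butyldimethylsilyl)oxy]-6α-hydroxy-9β-[(triethylsilyl)oxy]-5β-drim-7-en-11-oate | O[C@H]1C=C(CO[Si](C)(C)C(C)(C)C)[C@@](O[Si](CC)(CC)CC)(C(=O)OCc3ccc(OC)cc3)[C@@]2(C)CCCC(C)(C)[C@@H]12
F2 | step 3 | (1R,2S,5R)-5-methyl-2-(2-phenylpropan-2-yl)cyclohexyl 5,5-dimethyl-2-oxocyclohexane-1-carboxylate | CC(C)(c1ccccc1)[C@@H]2CC[C@@H](C)C[C@H]2OC(=O)C3CC(C)(C)CCC3=O
F3 | step 3 | (1R,2S,5R)-5-methyl-2-(2-phenylpropan-2-yl)cyclohexyl 3,3-dimethyl-6-oxocyclohex-1-ene-1-carboxylate | CC(C)(c1ccccc1)[C@@H]2CC[C@@H](C)C[C@H]2OC(=O)C3=CC(C)(C)CCC3=O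
F4 | step 3 | (1R,2S,5R)-5-methyl-2-(2-phenylpropan-2-yl)cyclohexyl (1R,6R)-6-ethenyl-1,5,5-trimethyl-2-oxocyclohexane-1-carboxylate | CC(C)(c1ccccc1)[C@@H]2CC[C@@H](C)C[C@H]2OC(=O)[C@@]3(C)C(=O)CCC(C)(C)[C@H]3C=C
F5 | step 3 | (1R,2S,5R)-5-methyl-2-(2-phenylpropan-2-yl)cyclohexyl 2-hydroxy-6-(hydroxymethyl)-1,5,5-trimethylcyclohexane-1-carboxylate (ester and hydroxymethyl cis; C2 epimers) | CC(C)(c1ccccc1)[C@@H]2CC[C@@H](C)C[C@H]2OC(=O)[C@@]3(C)C(O)CCC(C)(C)[C@H]3CO
F6 | step 13 | triethylsilyl 12-[(tert-butyldimethylsilyl)oxy]-9β-hydroxy-7-iodo-6-[(triethylsilyl)oxy]-6,7-seco-5β-drim-7(Z)-en-11-oate | I/C=C(/CO[Si](C)(C)C(C)(C)C)[C@@](O)(C(=O)O[Si](CC)(CC)CC)[C@@]1(C)CCCC(C)(C)[C@H]1CO[Si](CC)(CC)CC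
F7 | step 13 | 12-[(tert-butyldimethylsilyl)oxy]-9β-hydroxy-7-iodo-6-[(triethylsilyl)oxy]-6,7-seco-5β-drim-7(Z)-en-11-oic acid | I/C=C(/CO[Si](C)(C)C(C)(C)C)[C@@](O)(C(=O)O)[C@@]1(C)CCCC(C)(C)[C@H]1CO[Si](CC)(CC)CC
F8 | step 13 | 4-methoxybenzyl 12-[(tert-butyldimethylsilyl)oxy]-9β-hydroxy-7-iodo-6-[(triethylsilyl)oxy]-6,7-seco-5β-drim-7(Z)-en-11-oate | I/C=C(/CO[Si](C)(C)C(C)(C)C)[C@@](O)(C(=O)OCc1ccc(OC)cc1)[C@@]2(C)CCCC(C)(C)[C@H]2CO[Si](CC)(CC)CC
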